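Which ends with more D after 1.0 h at 0 °C: E fed over 30 min, or E charged at once?

| flask | E | L | temperature | remark | time |
|---|---|---|---|---|---|
| red | 0.40 M (fed, over 30 min) | 0.020 M | −15 °C | run made earlier |  |
| blue | 0.40 M (fed, over 30 min) | 0.030 M | 0 °C | run made earlier |  |
| midnight | 0.40 M (fed, over 30 min) | 0.0400 M | 0 °C |  | 1.0 h |
| dawn | 0.40 M | 0.0400 M | 0 °C | everything together at the start | 1.0 h |

- red (time / min: D / %, E / %): 6.00: 0, 19.7; 8.00: 0.3, 26.2; 12.0: 0.6, 39.2; 20.0: 1.6, 64.3; 30.0: 4.1, 94.2; 50.0: 9.5, 87.2; 80.0: 16.6, 78.1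
- blue (time / min: D / %, E / %): 5.00: 0.5, 15.7; 10.0: 3.4, 29.1; 15.0: 7.1, 40.5; 20.0: 11.8, 51.0; 25.0: 17.4, 59.7; 30.0: 25.0, 67.8; 40.0: 36.7, 50.2

(each reading ± 0.3 percentage points)

- on the list of suspects stand: E -> D; E -> X; X -> J; X -> Q; J <-> Q; L + J -> G
- percentages count the whole charge, also what has not yet gone in

- which of the two ends with the higher amount of D, in percent of the E charged ("neither" if they lie within 2 percentage points) (midnight / dawn / neither)
- D at the end, in percent of the E charged, midnight
- D at the end, in percent of the E charged, dawn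

The concentration I needed was that of E. After the feed of the red run, E fell at 0.00386 min⁻¹ and later at 0.00367 min⁻¹, nearly equal readings while E dropped, so I took the loss as first order in E. The two blue readings after the feed gave the loss constant 0.0301 min⁻¹, the fraction of the E present that goes per minute at 0 °C. By 40.0 min, blue's D was 73.7% of the E lost; I called this the D share, or selectivity. Blue had L at 0.030 M, and I carried both numbers to 0.0400 M unproved.

I followed midnight through blue. In the first minutes the feed brought 0.0333 min⁻¹ of the charge per minute, while the loss took 0.00472 min⁻¹, so E built up. At the end of the feed the loss had reached 0.0204 min⁻¹, still below the feed, and blue held E at 67.8%. From there E simply decays, so over the remaining 30.0 min I reckoned midnight's E down to 27.5%, which gives D 53.4%. Dawn decays for the whole time, to E 16.5% and D 61.6%. That is 8.2 percentage points above midnight, outside the margin of 2 points.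

The forecast said dawn, with 54% for midnight and 62% for dawn: “Dawn wins because E spends longer in the flask”.

The flask gave dawn, with D 52.8% in midnight and 60.6% in dawn.

    E → D (k = 0.0210 min⁻¹, Ea = 77.0 kJ mol⁻¹)
    E → X (k = 0.00730 min⁻¹, Ea = 82.0 kJ mol⁻¹)
    X → J (k = 0.0100 min⁻¹, Ea = 90.0 kJ mol⁻¹)
    X → Q (k = 0.00930 min⁻¹, Ea = 81.0 kJ mol⁻¹)
    J ⇌ Q (K = 16.0, k = 0.00300 min⁻¹, Ea = 84.0 kJ mol⁻¹, ΔH = −68.0 kJ mol⁻¹)
    L + J → G (k = 0.190 M⁻¹ min⁻¹, Ea = 50.0 kJ mol⁻¹)
    (constants at 0 °C)

The way E goes in is the main reason for the gap: dawn, given midnight's feed, ends at 52.8% D instead of 60.6%. Read at 2.5 h, midnight's neighbour should hold E 1.84% and D 72.3% by this reckoning; the computed flask holds E 2.3% and D 72.5%.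

(Readings and results come from a simulation for substances that don't exist; noise was put on by code.)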